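**Retrosynthetic overview**
1. The last bond made is the tertiary C–O bond: the target is the Markovnikov hydrate of an exocyclic methylene on ring B. Just before that come dehydrogenation of the δ-lactone and 1,4-reduction of the cage enoate.
2. The cage comes from an intramolecular Diels–Alder reaction of a 6-alkyl-6-methylcyclohexa-2,4-dienone (rings D and E) with a methylidenecyclohexane (ring B). Ring C and the bicyclo[2.2.2]octane form together.
3. The dienone comes from alkylative dearomatization of a bromo-hydroxy-methylphthalide by a ring A/B iodide. The bromine blocks the second ortho carbon and then becomes the second ring methyl (Stille).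
4. The ring A/B iodide comes from a spiro enone built from mesityl oxide, methyl acrylate and methyl vinyl ketone (chiral-imine Michael, C–O lactonization, Robinson aldol), followed by deconjugative hydroxymethylation, methylenation and iodination.
5. Ring order: A (lactone, C–O) → B → E on the arene (carbonylative lactonization) → C and D in one cycloaddition → final C–O hydration.

Which enantiomer of the amine in step 2 gives the quaternary carbon drawn is fixed in a first screen.

Notation: ring A = δ-lactone, B = cyclohexane, C = cyclopentane, D = cyclohexanone of the bicyclo[2.2.2]octane, E = γ-lactone. dppp = 1,3-bis(diphenylphosphino)propane. Co(salen) = [N,N′-bis(3,5-di-tert-butylsalicylidene)ethane-1,2-diaminato]cobalt, a complex of divalent cobalt.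

**Step 1**
Reactants: 1 4-methylpent-3-en-2-one (mesityl oxide); 2 methyl prop-2-enoate (methyl acrylate)
Product: 3 methyl 4-acetyl-5-methylhex-5-enoate (racemic)
Conditions: t-BuOK (0.1 equiv), t-BuOH, 25 °C
Reagents that add atoms: none
Why: Base-catalysed Michael addition of the extended (thermodynamic) dienolate of mesityl oxide through its α-carbon, which leaves the deconjugated isopropenyl ketone; the new stereocenter is racemic and is erased and re-set in step 2.

**Step 2**
Reactants: 3 methyl 4-acetyl-5-methylhex-5-enoate; 4 1-phenylethan-1-amine (the enantiomer that gives (4R)-8); 5 but-3-en-2-one (methyl vinyl ketone)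
Product: 8 methyl (4R)-4-acetyl-7-oxo-4-(prop-1-en-2-yl)octanoate, via ketimine 6 (not isolated), via adduct ketimine 7 (not isolated)
Conditions: 4 (1.05 equiv), TsOH (cat.), cyclohexane, reflux; then 5, THF, 25 °C; then 10% aq. AcOH, 25 °C
Reagents that add atoms: water, O
Why: d'Angelo deracemizing Michael addition: the more substituted secondary enamine tautomer of the chiral ketimine adds to the enone through a compact aza-ene-like transition state on the face away from the phenyl group, which sets the quaternary carbon (the later spiro carbon), and aqueous acid then frees the ketone.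

**Step 3**
Reactants: 8 methyl (4R)-4-acetyl-7-oxo-4-(prop-1-en-2-yl)octanoate
Product: 9 (5R)-5-acetyl-6,6-dimethyl-5-(3-oxobutyl)oxan-2-one
Conditions: TsOH·H2O (1.1 equiv), PhMe, 60 °C
Reagents that add atoms: water, O
Why: Acid-mediated Markovnikov lactonization: protonation of the isopropenyl group gives a tertiary cation that the ester oxygen captures to close ring A with loss of methanol, and no stereocenter is touched.

**Step 4**
Reactants: 9 (5R)-5-acetyl-6,6-dimethyl-5-(3-oxobutyl)oxan-2-one
Product: 10 (6S)-1,1,7-trimethyl-2-oxaspiro[5.5]undec-7-ene-3,9-dione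
Conditions: pyrrolidine (0.2 equiv), AcOH (0.2 equiv), PhMe, 80 °C
Reagents that add atoms: none
Why: Robinson-type intramolecular aldol condensation in which the enamine of the unhindered methyl ketone attacks the hindered acetyl group and dehydration gives the 3-methylcyclohex-2-enone (ring B); the quaternary center is unchanged.

**Step 5**
Reactants: 10 (6S)-1,1,7-trimethyl-2-oxaspiro[5.5]undec-7-ene-3,9-dione
Product: 11 (6S,8R)-8-(hydroxymethyl)-1,1-dimethyl-7-methylidene-2-oxaspiro[5.5]undecane-3,9-dione
Conditions: KN(SiMe3)2 (0.95 equiv), THF, −78 to 0 °C; CH2O (gas), −78 °C; AcOH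
Reagents that add atoms: formaldehyde, C=O
Why: Deconjugative α-hydroxymethylation (aldol reaction of the extended dienolate, formed by γ-deprotonation of the ring methyl, at its α-carbon), which moves the double bond to the exocyclic position; allylic strain holds the CMe2–O carbon of ring A pseudo-axial, so formaldehyde adds to the opposite face and sets the ring CH carbon.

**Step 6**
Reactants: 11 (6S,8R)-8-(hydroxymethyl)-1,1-dimethyl-7-methylidene-2-oxaspiro[5.5]undecane-3,9-dione
Product: 12 (6S,8R)-8-(hydroxymethyl)-1,1-dimethyl-7,9-dimethylidene-2-oxaspiro[5.5]undecan-3-one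
Conditions: Zn, CH2Br2, TiCl4, THF/CH2Cl2, 0 to 25 °C
Reagents that add atoms: dibromomethane, BrCBr
Why: Lombardo methylenation, a non-basic zinc–titanium carbenoid olefination that converts the ketone into the second exocyclic methylene without retro-aldol cleavage, epimerization of the adjacent CH or migration of the β,γ-double bond, and leaves the lactone alone.

**Step 7**
Reactants: 12 (6S,8R)-8-(hydroxymethyl)-1,1-dimethyl-7,9-dimethylidene-2-oxaspiro[5.5]undecan-3-one
Product: 13 (6S,8R)-8-(iodomethyl)-1,1-dimethyl-7,9-dimethylidene-2-oxaspiro[5.5]undecan-3-one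
Conditions: I2, PPh3, imidazole, CH2Cl2, 0 °C
Reagents that add atoms: iodine, II
Why: Appel iodination of the primary alcohol (alkoxyphosphonium formation, then SN2 displacement by iodide at the CH2 carbon), so no stereocenter is involved.

**Step 8**
Reactants: 14 3-hydroxy-2-methylbenzoic acid
Product: 15 3-(hydroxymethyl)-2-methylphenol
Conditions: BH3·THF, THF, 0 to 25 °C; aq. work-up
Reagents that add atoms: none
Why: Chemoselective borane reduction of the carboxylic acid through its acyloxyborane to the benzylic alcohol, with the phenol untouched.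

**Step 9**
Reactants: 15 3-(hydroxymethyl)-2-methylphenol
Product: 16 4,6-dibromo-3-(hydroxymethyl)-2-methylphenol
Conditions: NBS (2.05 equiv), MeCN, 0 °C
Reagents that add atoms: N-bromosuccinimide, O=C1CCC(=O)N1Br
Why: Electrophilic aromatic bromination at the two free positions ortho and para to the phenol OH, the third activated position being occupied by the methyl group.

**Step 10**
Reactants: 16 4,6-dibromo-3-(hydroxymethyl)-2-methylphenol
Product: 17 6-bromo-5-hydroxy-4-methyl-2-benzofuran-1(3H)-one
Conditions: Pd(OAc)2 (3 mol %), dppp (6 mol %), CO (1 atm), NEt3, DMF, 80 °C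
Reagents that add atoms: carbon monoxide, [C-]#[O+]
Why: Palladium-catalysed carbonylative lactonization (oxidative addition, CO insertion, intramolecular capture by the alcohol): only the bromide ortho to the CH2OH group can close the five-membered lactone (ring E), so the bromide next to the phenol survives.

**Step 11**
Reactants: 17 6-bromo-5-hydroxy-4-methyl-2-benzofuran-1(3H)-one; 13 (6S,8R)-8-(iodomethyl)-1,1-dimethyl-7,9-dimethylidene-2-oxaspiro[5.5]undecan-3-one
Product: 18 (4R)-6-bromo-4-{[(6S,8R)-1,1-dimethyl-7,9-dimethylidene-3-oxo-2-oxaspiro[5.5]undecan-8-yl]methyl}-4-methyl-2-benzofuran-1,5(3H,4H)-dione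
Conditions: LiOt-Bu (1.0 equiv), PhMe, 25 °C; then 13, 90 °C
Reagents that add atoms: none
Why: Alkylative dearomatization (C-alkylation of the phenoxide): the tight lithium ion pair in toluene favours attack through the methyl-bearing ortho carbon, the brominated ortho carbon is deactivated and the para carbon is blocked; the new quaternary center is not controlled (about 1:1) and 18 is separated from its epimer, which cannot cyclize in step 13.

**Step 12**
Reactants: 18 bromo dienone from step 11
Product: 19 (4R)-4-{[(6S,8R)-1,1-dimethyl-7,9-dimethylidene-3-oxo-2-oxaspiro[5.5]undecan-8-yl]methyl}-4,6-dimethyl-2-benzofuran-1,5(3H,4H)-dione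
Conditions: SnMe4, Pd(PPh3)4 (5 mol %), DMF, 70 °C
Reagents that add atoms: tetramethylstannane, C[Sn](C)(C)C
Why: Stille cross-coupling of the α-bromo dienone (oxidative addition, methyl transfer from tin, reductive elimination) installs the second ring methyl group without touching a stereocenter.

**Step 13**
Reactants: 19 methyl dienone from step 12
Product: 20 hexacyclic Diels–Alder adduct (ring-E enoate)
Conditions: PhMe (0.01 M), BHT, 150 °C, sealed tube
Reagents that add atoms: none
Why: Intramolecular Diels–Alder reaction of the cyclohexa-2,4-dienone with the exocyclic methylene that is not flanked by the spiro carbon: the three-atom tether fixes the regiochemistry and forces addition on the dienone face that carries the tether and on the alkene face cis to the tether CH2, which gives the cis-fused ring C and the bicyclo[2.2.2]octenone and sets both bridgeheads and the new quaternary ring-B carbon, while the other methylene would have to form a quaternary carbon beside the spiro carbon and does not compete.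

**Step 14**
Reactants: 20 hexacyclic Diels–Alder adduct (ring-E enoate)
Product: 22 hexacyclic keto bis-lactone (ring E saturated), via lactone α-epimer 21 (not isolated)
Conditions: Cu(OAc)2 (5 mol %), 1,2-bis(diphenylphosphino)benzene (5 mol %), (HMe2Si)2O, t-BuOH, PhMe, 25 °C; then DBU (0.3 equiv), 60 °C
Reagents that add atoms: none
Why: Copper hydride 1,4-reduction of the unsaturated γ-lactone (the isolated methylene and the hindered, non-enolizable ketone are inert) gives mainly the kinetic α-epimer by protonation from the open ketone-bridge side, and base equilibration then moves the epimerizable lactone α-carbon to the isomer whose carbonyl carbon lies on the ketone-bridge side, away from the ring-B methylenes.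

**Step 15**
Reactants: 22 hexacyclic keto bis-lactone (ring E saturated)
Product: 24 exo-methylene enoate (dehydration product of the target), via α-phenylselanyl lactone 23 (not isolated)
Conditions: LiN(i-Pr)2 (1.1 equiv), THF, −78 °C; PhSeBr; then H2O2, pyridine, CH2Cl2, 0 to 25 °C
Reagents that add atoms: none
Why: α-Selenenylation of the less hindered δ-lactone enolate and selenoxide syn-elimination give the endocyclic (Z) α,β-unsaturated lactone of ring A; the ketone has no α-hydrogen and the hindered γ-lactone α-CH is not deprotonated under kinetic conditions.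

**Step 16**
Reactants: 24 exo-methylene enoate (dehydration product of the target)
Product: 25 target CNP0222978.3
Conditions: Co(salen) (5 mol %), N-fluoro-2,4,6-trimethylpyridinium triflate, PhSiH3, H2O, acetone, 0 °C
Reagents that add atoms: water, O
Why: Proposed new method: hydrogen-atom transfer from a cobalt hydride to the 1,1-disubstituted alkene gives the tertiary radical, the N-fluoropyridinium oxidant turns it through an alkylcobalt species into a tertiary cation equivalent (radical–polar crossover), and water captures it, which amounts to a Markovnikov hydration that leaves the electron-poor enoate alone; water enters on the face away from the adjacent CMe2–O carbon of ring A (the same cation is the presumed biosynthetic one), which sets the carbinol carbon; the closest known reactions are the Mukaiyama hydration and cobalt-salen-catalysed hydroalkoxylation of unactivated alkenes, not yet shown with water as the nucleophile on a hindered alkene beside an enoate.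

**Compound list**
1 | 4-methylpent-3-en-2-one (mesityl oxide) | CC(=O)C=C(C)C | starting material
2 | methyl prop-2-enoate (methyl acrylate) | C=CC(=O)OC | starting material
3 | methyl 4-acetyl-5-methylhex-5-enoate (racemic) | CC(=O)C(CCC(=O)OC)C(C)=C | intermediate
4 | 1-phenylethan-1-amine (one enantiomer; amine stereocenter left unspecified in the SMILES of 4, 6 and 7) | CC(N)c1ccccc1 | starting material
5 | but-3-en-2-one (methyl vinyl ketone) | C=CC(C)=O | starting material
6 | N-(1-phenylethyl) ketimine of 3 | CC(=NC(C)c1ccccc1)C(CCC(=O)OC)C(C)=C | intermediate (not isolated)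
7 | N-(1-phenylethyl) ketimine of 8 at the acetyl group (quaternary carbon set) | CC(=O)CC[C@](C(C)=C)(CCC(=O)OC)C(C)=NC(C)c1ccccc1 | intermediate (not isolated)
8 | methyl (4R)-4-acetyl-7-oxo-4-(prop-1-en-2-yl)octanoate | CC(=O)CC[C@](C(C)=C)(CCC(=O)OC)C(C)=O | intermediate
9 | (5R)-5-acetyl-6,6-dimethyl-5-(3-oxobutyl)oxan-2-one | CC(=O)CC[C@]1(CCC(=O)OC1(C)C)C(C)=O | intermediate
10 | (6S)-1,1,7-trimethyl-2-oxaspiro[5.5]undec-7-ene-3,9-dione | O=C1CC[C@]2(CCC(=O)OC2(C)C)C(C)=C1 | intermediate
11 | (6S,8R)-8-(hydroxymethyl)-1,1-dimethyl-7-methylidene-2-oxaspiro[5.5]undecane-3,9-dione | O=C1CC[C@]2(CCC(=O)OC2(C)C)C(=C)[C@@H]1CO | intermediate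
12 | (6S,8R)-8-(hydroxymethyl)-1,1-dimethyl-7,9-dimethylidene-2-oxaspiro[5.5]undecan-3-one | C=C1CC[C@]2(CCC(=O)OC2(C)C)C(=C)[C@@H]1CO | intermediate
13 | (6S,8R)-8-(iodomethyl)-1,1-dimethyl-7,9-dimethylidene-2-oxaspiro[5.5]undecan-3-one | C=C1CC[C@]2(CCC(=O)OC2(C)C)C(=C)[C@@H]1CI | intermediate
14 | 3-hydroxy-2-methylbenzoic acid | Cc1c(O)cccc1C(=O)O | starting material
15 | 3-(hydroxymethyl)-2-methylphenol | Cc1c(O)cccc1CO | intermediate
16 | 4,6-dibromo-3-(hydroxymethyl)-2-methylphenol | Cc1c(O)c(Br)cc(Br)c1CO | intermediate
17 | 6-bromo-5-hydroxy-4-methyl-2-benzofuran-1(3H)-one | O=C1OCc2c(C)c(O)c(Br)cc12 | intermediate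
18 | (4R)-6-bromo-4-{[(6S,8R)-1,1-dimethyl-7,9-dimethylidene-3-oxo-2-oxaspiro[5.5]undecan-8-yl]methyl}-4-methyl-2-benzofuran-1,5(3H,4H)-dione | C=C1CC[C@]2(CCC(=O)OC2(C)C)C(=C)[C@@H]1C[C@@]3(C)C(=O)C(Br)=CC4=C3COC4=O | intermediate
19 | (4R)-4-{[(6S,8R)-1,1-dimethyl-7,9-dimethylidene-3-oxo-2-oxaspiro[5.5]undecan-8-yl]methyl}-4,6-dimethyl-2-benzofuran-1,5(3H,4H)-dione | C=C1CC[C@]2(CCC(=O)OC2(C)C)C(=C)[C@@H]1C[C@@]3(C)C(=O)C(C)=CC4=C3COC4=O | intermediate
20 | Diels–Alder adduct: hexacyclic keto bis-lactone; ring A is the saturated δ-lactone spiro to ring B; ring B keeps one exocyclic methylene beside the spiro carbon and is cis-fused to ring C; the C=C of the bicyclo[2.2.2]octenone is conjugated to the ring-E lactone; stereocenters as in the target | CC1(C)OC(=O)CC[C@]12CC[C@@]13C[C@@]4(C)C=C5C(=O)OC[C@]51[C@@](C)(C[C@H]3C2=C)C4=O | intermediate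
21 | dihydro-20 with the ring-E carbonyl carbon on the ring-B side (epimer of 22 at the γ-lactone α-carbon) | CC1(C)OC(=O)CC[C@]12CC[C@@]13C[C@@]4(C)C[C@H]5C(=O)OC[C@]51[C@@](C)(C[C@H]3C2=C)C4=O | intermediate (not isolated)
22 | dihydro-20 (bicyclo[2.2.2]octanone) with the ring-E carbonyl carbon on the side of the ketone bridge, as in the target | CC1(C)OC(=O)CC[C@]12CC[C@@]13C[C@@]4(C)C[C@@H]5C(=O)OC[C@]51[C@@](C)(C[C@H]3C2=C)C4=O | intermediate
23 | 22 with a phenylselanyl group on the α-carbon of ring A (mixture at that carbon) | CC1(C)OC(=O)C([Se]c6ccccc6)C[C@]12CC[C@@]13C[C@@]4(C)C[C@@H]5C(=O)OC[C@]51[C@@](C)(C[C@H]3C2=C)C4=O | intermediate (not isolated)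
24 | dehydration product of the target: ring A is the (Z) α,β-unsaturated δ-lactone and ring B carries the exocyclic methylene beside the spiro carbon; all other stereocenters as in the target | CC1(C)OC(=O)C=C[C@]12CC[C@@]13C[C@@]4(C)C[C@@H]5C(=O)OC[C@]51[C@@](C)(C[C@H]3C2=C)C4=O | intermediate
25 | target CNP0222978.3: tertiary alcohol with OH and CH3 on the ring-B carbon beside the spiro carbon, OH cis to the ring-C CH2 and to the vinyl carbon of ring A | CC1(C)OC(=O)C=C[C@]12CC[C@@]13C[C@@]4(C)C[C@@H]5C(=O)OC[C@]51[C@@](C)(C[C@H]3[C@@]2(C)O)C4=O | target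

**Step count and risks**
Total step count: 16. Longest linear sequence: 13 steps (steps 1 to 7, then 11 to 16).

Three steps most likely to fail:

Step 11 (alkylative dearomatization). O-alkylation and the slow SN2 reaction of the β-branched iodide can win over C-alkylation. The fallback reverses the polarity of the linking CH2 and brings in the ring methyl last; it sets out from 10 and 17. Oxidation of 17 with Ag2O gives the o-quinone methide F1. The potassium dienolate of 10 adds to it through its α-carbon (Michael addition, same facial rule as in step 5) to give the phenol ketone F2. Lombardo methylenation gives the bis-methylene phenol F3. C-methylation of its phenoxide at the benzyl-bearing ortho carbon (t-BuOK, MeI, PhMe) gives 18, where the route is rejoined.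

Step 13 (Diels–Alder). Only 19 can reach the transition state; its epimer at the quaternary dienone carbon cannot, and dimerization of the dienone competes at 150 °C. The fallback makes the step stereoconvergent by light instead of separating epimers; it sets out from 19 taken together with its unseparated (4S)-epimer F4 from steps 11 and 12. The pair is heated in toluene under 365 nm irradiation. Linearly conjugated cyclohexa-2,4-dienones open to dienyl ketenes (here the dienyl ketene F5) that close again thermally to either epimer. The unreactive epimer is therefore fed back into 19 while 19 is drained by the cycloaddition; the route is rejoined at 20.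

Step 16 (proposed hydration). The enoate may be reduced, the tertiary cation may rearrange, or water may enter from the wrong face. The fallback uses known chemistry and changes the order so that no enoate is present; it sets out from 22. A classical Mukaiyama hydration (Co(acac)2, O2, PhSiH3, THF/i-PrOH, then PPh3) gives the tertiary alcohol F6. LiN(i-Pr)2 (2.2 equiv) and PhSeBr give the selenide F7, and H2O2 elimination gives 25, where the route is rejoined.

Further compounds
F1 | step 11 | 6-bromo-4-methylidene-2-benzofuran-1,5(3H,4H)-dione | C=C1C(=O)C(Br)=CC2=C1COC2=O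
F2 | step 11 | (6S,8S)-8-[(6-bromo-5-hydroxy-1-oxo-1,3-dihydro-2-benzofuran-4-yl)methyl]-1,1-dimethyl-7-methylidene-2-oxaspiro[5.5]undecane-3,9-dione | O=C1CC[C@]2(CCC(=O)OC2(C)C)C(=C)[C@@H]1Cc1c(O)c(Br)cc2C(=O)OCc12
F3 | step 11 | (6S,8R)-8-[(6-bromo-5-hydroxy-1-oxo-1,3-dihydro-2-benzofuran-4-yl)methyl]-1,1-dimethyl-7,9-dimethylidene-2-oxaspiro[5.5]undecan-3-one | C=C1CC[C@]2(CCC(=O)OC2(C)C)C(=C)[C@@H]1Cc1c(O)c(Br)cc2C(=O)OCc12
F4 | step 13 | (4S)-epimer of 19 (quaternary dienone carbon inverted) | C=C1CC[C@]2(CCC(=O)OC2(C)C)C(=C)[C@@H]1C[C@]3(C)C(=O)C(C)=CC4=C3COC4=O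
F5 | step 13 | dienyl ketene from ring opening of 19 between the ketone carbon and the quaternary carbon | O=C=C(C)/C=C1/C(=O)OCC1=C(C)C[C@@H]1C(=C)CC[C@]2(CCC(=O)OC2(C)C)C1=C
F6 | step 16 | Markovnikov hydrate of 22 (7,8-dihydro target, ring A saturated) | CC1(C)OC(=O)CC[C@]12CC[C@@]13C[C@@]4(C)C[C@@H]5C(=O)OC[C@]51[C@@](C)(C[C@H]3[C@@]2(C)O)C4=O
F7 | step 16 | F6 with a phenylselanyl group on the α-carbon of ring A | CC1(C)OC(=O)C([Se]c6ccccc6)C[C@]12CC[C@@]13C[C@@]4(C)C[C@@H]5C(=O)OC[C@]51[C@@](C)(C[C@H]3[C@@]2(C)O)C4=O
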